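All runs are simulated with made-up constants.

The examiner lays out three earlier runs and a new flask, charged like larch and birch but at a middle strength, and wants three numbers at 20 h.

common to all: gas 200 mM (held); free catalyst 14 mM
- larch: left-handed substrate 0.50 M; right-handed substrate 0.50 M; added ligand 11 mM; run made earlier
- birch: left-handed substrate 2 M; right-handed substrate 2 M; added ligand 11 mM; run made earlier
- elm: left-handed substrate 1 M; right-handed substrate 1 M; added ligand 16 mM; run made earlier
- flask: left-handed substrate 1.0 M; right-handed substrate 1.0 M; added ligand 11 mM; time 20 h

- larch (time / h: left-handed substrate / %, right-handed substrate / %): 1.50: 49.7, 49.5; 4.00: 47.3, 49.2; 8.00: 45.0, 50.0; 20.0: 42.1, 47.5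
- birch (time / h: left-handed substrate / %, right-handed substrate / %): 5.00: 47.3, 49.5; 10.0: 45.8, 47.9; 15.0: 43.5, 48.2; 20.0: 43.6, 46.8
- elm (time / h: left-handed substrate / %, right-handed substrate / %): 1.50: 50.2, 50.5; 4.00: 49.4, 50.0; 8.00: 46.9, 49.3; 20.0: 46.2, 47.9

(scatter of a reading: 0.5 percentage points)

- part of the left-handed substrate and right-handed substrate charged together that has reacted at 20 h
- excess of left-handed product over right-handed product in the product at 20 h
- excess of right-handed substrate over left-handed substrate among what is left of the two at 20 h

- free catalyst is single-handed; left-handed substrate and right-handed substrate are mirror images of each other, charged as a racemate, each of them at the stated concentration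
- at the start none of the gas is in solution
- an excess is below zero if the other one leads

"How much reacts?" Larch lost 10.4% of its charge by 20.0 h and birch 9.60%, at 0.50 M and 2 M of each substrate. I take their mean, 10.0%, for the flask.

"And the excess in the product?" Pooled over the three runs at 20.0 h, one number stands at 39.8%: the gap share, right-handed minus left-handed substrate over the part reacted, both as fractions of the charge.

"Is that the excess?" Not if the substrates cross. In a closed flask where substrate either reacts or crosses to its mirror form (racemisation), each molecule crossing from the richer side narrows the gap by two. The product excess is then the gap share plus twice the crossed part over the part reacted, and while the crossing runs from the richer side, the gap share is a floor.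

"Do the readings show crossing?" Pooled at 8.00 h in larch and elm and 10.0 h in birch, the share was 62.9%, higher than later. With 0.5 percentage points on each reading, that is a hint.

"Your commitment?" Product excess above the earlier reading of 62.9%, and a substrate excess of 4.42%.

The forecast gives 10% (8.5% to 11.5%), 48% (35% to 60%) and 5.3% (3.7% to 7%); its maker chose to “fit the gap between right- and left-handed substrate against conversion”. Its product excess lies below the figure I committed to, and its substrate excess differs from mine.

The flask gives 10.5%, 97.6% and 4.91%.

    partner + free catalyst + right-handed substrate → free catalyst + right-handed product (k = 0.00540 M⁻² min⁻¹)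
    partner + free catalyst + left-handed substrate → free catalyst + left-handed product (k = 0.480 M⁻² min⁻¹)
    free catalyst → spent catalyst (k = 0.00160 min⁻¹)
    gas ⇌ partner, rate k4*(csat - [partner]) (kL = 0.0100 min⁻¹)
    left-handed substrate ⇌ right-handed substrate (k = 7.30 × 10⁻⁴ min⁻¹)
    free catalyst + added ligand ⇌ idle complex, settled at all times (K = 1600 M⁻¹)

The product excess stands above the forecast's range, while this flask's gap share is 41.9%. By the balance, 2.93% of the charge crossed in this flask. A neighbouring flask is charged with 0.056 M of free catalyst, the other charges unchanged. It reacts to 39.0% with a product excess of 96.9% and a substrate excess of 23.8%, so its gap share is 37.2%. The same balance gives about 11.6% of the charge crossed in that neighbouring flask.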